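**Plan**

1. Retrosynthesis (chain numbered as the nonanoic acid, C1 = CO2H, C9 = ketone): first the tert-butyl ester and the TBS ether are put back. The dihydropyranone is then opened at C3–C4 and at the O1–C2 ester bond, giving a side-chain acyl Meldrum's acid and methyl (R)-3-hydroxybutanoate. The chain is then cut at C4–C5 (cross-metathesis, hydrogenation) and at C2–C3 (enolate allylation).
2. Enabling feature: ring carbon C3 is a tricarbonylmethane carbon, flanked by lactone C2, enol C4 and the side-chain ketone. Opened at C3–C4 it is the doubly activated CH2 of an acylacetate, and O1–C6(CH3)–C5–C4 is a 3-hydroxybutanoate whose ester carbon C4 lies five atoms from C3. The acidic enol product makes the closure irreversible.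
3. Forward: the stereotriad fragment (5 steps) and the methyl-branched acid (2 steps) are joined by cross-metathesis and hydrogenated. The chain acid is converted to its acyl Meldrum's acid, and the only ring is then made in one flask by acylketene capture and C3–C4 closure. Acidolysis ends the route.
4. Stereochemistry: ring C6 comes from methyl (R)-3-hydroxybutanoate, chain C6 from (R)-β-citronellene and the sec-butyl center from (S)-2-methylbutanoic acid. The carbinol is set by (R)-BINAP–ruthenium hydrogenation, and chain C2 by chelate-controlled anti alkylation relayed from the carbinol.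

Key step: step 11

Remark: the acyl Meldrum's acids and the 3-acyl-4-hydroxy-dihydropyranone are written as the enol tautomers, as in the target; the alkene of 13 should form as an E/Z mixture and is drawn E because step 9 removes it.

**Step 1**
Reactants: 1 (S)-2-methylbutanoic acid
Product: 2 5-[(2S)-1-hydroxy-2-methylbutylidene]-2,2-dimethyl-1,3-dioxane-4,6-dione
Conditions: Meldrum's acid, DCC, DMAP, CH2Cl2, 0 °C → rt; filter, wash with cold aq KHSO4
Reagents that add atoms: Meldrum's acid (2,2-dimethyl-1,3-dioxane-4,6-dione), CC1(C)OC(=O)CC(=O)O1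
Why: Carbodiimide activation and DMAP-catalysed C-acylation of Meldrum's acid is the standard entry to acyl Meldrum's acids, and the alpha stereocenter, which carries no activating heteroatom, should not racemize under these near-neutral conditions.

**Step 2**
Reactants: 2 5-[(2S)-1-hydroxy-2-methylbutylidene]-2,2-dimethyl-1,3-dioxane-4,6-dione
Product: 4 tert-butyl (4S)-4-methyl-3-oxohexanoate, via acylketene 3 (not isolated)
Conditions: tBuOH, PhMe, 80 °C
Reagents that add atoms: tert-butanol, CC(C)(C)O
Why: Thermal retro-[4+2] fragmentation of the acyl Meldrum's acid releases acetone and CO2, and the resulting acylketene is trapped by tert-butanol to the beta-keto ester (acyl Meldrum's acid alcoholysis) without touching the stereocenter.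

**Step 3**
Reactants: 4 tert-butyl (4S)-4-methyl-3-oxohexanoate
Product: 5 tert-butyl (3S,4S)-3-hydroxy-4-methylhexanoate
Conditions: H2 (10 atm), RuCl2[(R)-BINAP] (0.5 mol %), MeOH, 50 °C
Reagents that add atoms: none
Why: Noyori asymmetric hydrogenation of a beta-keto ester, in which the ester carbonyl chelates ruthenium and (R)-BINAP directs hydride to the ketone face that gives the (3S) carbinol (the facial sense that gives (R)-3-hydroxybutanoate from acetoacetate, the descriptor changing because sec-butyl outranks CH2CO2tBu), the catalyst overriding the adjacent C4 center.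

**Step 4**
Reactants: 5 tert-butyl (3S,4S)-3-hydroxy-4-methylhexanoate
Product: 7 tert-butyl (2R)-2-[(1R,2S)-1-hydroxy-2-methylbutyl]pent-4-enoate, via dilithium alkoxide enolate 6 (not isolated)
Conditions: LiN(iPr)2 (2.2 equiv), THF, −78 → −30 °C; allyl bromide, DMPU, −78 → −20 °C; aq NH4Cl
Reagents that add atoms: allyl bromide, C=CCBr
Why: Fráter–Seebach alkylation, in which the lithium-bridged alkoxide enolate chelate is attacked by allyl bromide on the face opposite the C3 sec-butyl group, which should set C2 anti to the C3 oxygen, that is (2R).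

**Step 5**
Reactants: 7 tert-butyl (2R)-2-[(1R,2S)-1-hydroxy-2-methylbutyl]pent-4-enoate
Product: 8 tert-butyl (2R)-2-[(1R,2S)-1-[(tert-butyldimethylsilyl)oxy]-2-methylbutyl]pent-4-enoate
Conditions: TBSOTf, 2,6-lutidine, CH2Cl2, −78 → 0 °C
Reagents that add atoms: tert-butyldimethylsilyl triflate, CC(C)(C)[Si](C)(C)OS(=O)(=O)C(F)(F)F
Why: Silylation with a silyl triflate and a hindered pyridine base should cap the hindered secondary alcohol at low temperature faster than the reagent attacks the tert-butyl ester, and the TBS ether keeps the hydroxyl from being acylated by the carbodiimide-activated acid and by the acylketene later on.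

**Step 6**
Reactants: 9 (R)-3,7-dimethylocta-1,6-diene ((R)-β-citronellene)
Product: 11 (R)-4-methylhex-5-enal, via ozonide 10 (not isolated)
Conditions: O3/O2, CH2Cl2, −78 °C, Sudan Red 7B end point; PPh3, −78 °C → rt
Reagents that add atoms: ozone, [O-][O+]=O
Why: Chemoselective ozonolysis, since electrophilic ozone attacks the electron-rich trisubstituted alkene much faster than the monosubstituted vinyl group, so dosing to the dye end point and reducing the ozonide with PPh3 should give the aldehyde with the allylic stereocenter untouched.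

**Step 7**
Reactants: 11 (R)-4-methylhex-5-enal
Product: 12 (R)-4-methylhex-5-enoic acid
Conditions: NaClO2, NaH2PO4, 2-methyl-2-butene, tBuOH/H2O, 0 °C → rt
Reagents that add atoms: sodium chlorite, [Na+].[O-]Cl=O
Why: Pinnick oxidation converts the aldehyde to the acid under buffered conditions that neither epimerize nor isomerize, with 2-methyl-2-butene scavenging the hypochlorous acid that would otherwise add to the vinyl group.

**Step 8**
Reactants: 8 tert-butyl (2R)-2-[(1R,2S)-1-[(tert-butyldimethylsilyl)oxy]-2-methylbutyl]pent-4-enoate; 12 (R)-4-methylhex-5-enoic acid (2.5 equiv)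
Product: 13 (4R,5E,8R,9R,10S)-8-(tert-butoxycarbonyl)-9-[(tert-butyldimethylsilyl)oxy]-4,10-dimethyldodec-5-enoic acid
Conditions: second-generation Hoveyda–Grubbs catalyst (H2IMes)Cl2Ru=CH(C6H4-2-OiPr) (5 mol %), CH2Cl2, 40 °C
Reagents that add atoms: none
Why: Olefin cross-metathesis between the unhindered allyl group of 8 and the allylically branched vinyl group of 12, used in excess, should join the fragments through the C5=C6 bond of 13 with loss of ethylene, the catalyst tolerating the free acid, ester and silyl ether and the alkene geometry being irrelevant because step 9 saturates it.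

**Step 9**
Reactants: 13 (4R,5E,8R,9R,10S)-8-(tert-butoxycarbonyl)-9-[(tert-butyldimethylsilyl)oxy]-4,10-dimethyldodec-5-enoic acid
Product: 14 (4S,8R,9R,10S)-8-(tert-butoxycarbonyl)-9-[(tert-butyldimethylsilyl)oxy]-4,10-dimethyldodecanoic acid
Conditions: H2 (1 atm), 10% Pd/C, EtOAc, rt
Reagents that add atoms: none
Why: Heterogeneous catalytic hydrogenation saturates the disubstituted alkene while the tert-butyl ester, the silyl ether and all sp3 stereocenters are inert (the C4 descriptor changes from R to S only because the priorities change).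

**Step 10**
Reactants: 14 (4S,8R,9R,10S)-8-(tert-butoxycarbonyl)-9-[(tert-butyldimethylsilyl)oxy]-4,10-dimethyldodecanoic acid
Product: 15 tert-butyl (2R,6S)-2-[(1R,2S)-1-[(tert-butyldimethylsilyl)oxy]-2-methylbutyl]-9-(2,2-dimethyl-4,6-dioxo-1,3-dioxan-5-ylidene)-9-hydroxy-6-methylnonanoate
Conditions: Meldrum's acid, DCC, DMAP, CH2Cl2, 0 °C → rt; filter, wash with cold aq KHSO4
Reagents that add atoms: Meldrum's acid (2,2-dimethyl-1,3-dioxane-4,6-dione), CC1(C)OC(=O)CC(=O)O1
Why: The same carbodiimide-mediated C-acylation of Meldrum's acid as in step 1 turns the free carboxyl into a latent acylketene, the protected hydroxyl and the hindered tert-butyl ester taking no part.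

**Step 11**
Reactants: 15 tert-butyl (2R,6S)-2-[(1R,2S)-1-[(tert-butyldimethylsilyl)oxy]-2-methylbutyl]-9-(2,2-dimethyl-4,6-dioxo-1,3-dioxan-5-ylidene)-9-hydroxy-6-methylnonanoate; 16 methyl (R)-3-hydroxybutanoate (1.2 equiv)
Product: 19 tert-butyl (2R,6S)-2-[(1R,2S)-1-[(tert-butyldimethylsilyl)oxy]-2-methylbutyl]-9-[(6R)-4-hydroxy-6-methyl-2-oxo-5,6-dihydro-2H-pyran-3-yl]-6-methyl-9-oxononanoate, via acylketene 17 (not isolated), via acylacetate 18 (not isolated)
Conditions: PhMe, 90 °C; evaporate; then KOtBu (1.15 equiv), THF, 0 °C → rt; 1 M HCl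
Reagents that add atoms: none
Why: Heating 15 causes retro-[4+2] loss of acetone and CO2 to acylketene 17, whose ketene carbon is captured by the secondary hydroxyl of 16 to give acylacetate 18; one equivalent of KOtBu then deprotonates the doubly activated CH2 (future C3) and this enolate adds to the methyl ester carbonyl (future C4), expelling methoxide. The closest known reaction types are the alcoholysis of acyl Meldrum's acids and the Lacey–Dieckmann (intramolecular Claisen) cyclization of acylacetates of hydroxy esters. The dihydropyranone closes in the 6-exo-trig mode through the C3–C4 bond (ring atoms C3, C2, O1, C6, C5, C4). No stereocenter is created, and C6 is carried over from 16 because its C–O bond is never broken and it is not alpha to a carbonyl. The step needs C-acylation at C4 to win over base-induced loss of the acyloxy group from C6 and over enolization next to the tert-butyl ester with loss of silanolate; the large acidity gap between the C3–H and every other C–H means that a single equivalent of base sits on C3, and the enolized acyloxy group is a poor leaving group. Deprotonation of the tricarbonyl product (a vinylogous acid) by the methoxide set free should pull the otherwise reversible condensation to completion.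

**Step 12**
Reactants: 19 tert-butyl (2R,6S)-2-[(1R,2S)-1-[(tert-butyldimethylsilyl)oxy]-2-methylbutyl]-9-[(6R)-4-hydroxy-6-methyl-2-oxo-5,6-dihydro-2H-pyran-3-yl]-6-methyl-9-oxononanoate
Product: 20 (2R,6S)-2-[(1R,2S)-1-hydroxy-2-methylbutyl]-9-[(6R)-4-hydroxy-6-methyl-2-oxo-5,6-dihydro-2H-pyran-3-yl]-6-methyl-9-oxononanoic acid
Conditions: TFA/CH2Cl2/H2O (10:10:1), 0 °C → rt
Reagents that add atoms: none
Why: Acidolysis removes the tert-butyl ester as isobutene and hydrolyses the silyl ether in one operation (acid-mediated global deprotection), the tricarbonyl enol lactone and the beta-hydroxy acid being stable to trifluoroacetic acid at room temperature, so that no stereocenter is touched.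

**Compound list**

1 | (S)-2-methylbutanoic acid | CC[C@H](C)C(=O)O | starting material
2 | 5-[(2S)-1-hydroxy-2-methylbutylidene]-2,2-dimethyl-1,3-dioxane-4,6-dione | CC[C@H](C)C(O)=C1C(=O)OC(C)(C)OC1=O | intermediate
3 | (4S)-4-methylhex-1-ene-1,3-dione (acylketene) | CC[C@H](C)C(=O)C=C=O | intermediate
4 | tert-butyl (4S)-4-methyl-3-oxohexanoate | CC[C@H](C)C(=O)CC(=O)OC(C)(C)C | intermediate
5 | tert-butyl (3S,4S)-3-hydroxy-4-methylhexanoate | CC[C@H](C)[C@@H](O)CC(=O)OC(C)(C)C | intermediate
6 | dilithium (3R,4S)-1-tert-butoxy-4-methylhex-1-ene-1,3-diolate (chelated alkoxide enolate of 5) | CC[C@H](C)[C@@H]([O-])C=C([O-])OC(C)(C)C.[Li+].[Li+] | intermediate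
7 | tert-butyl (2R)-2-[(1R,2S)-1-hydroxy-2-methylbutyl]pent-4-enoate | CC[C@H](C)[C@@H](O)[C@@H](CC=C)C(=O)OC(C)(C)C | intermediate
8 | tert-butyl (2R)-2-[(1R,2S)-1-[(tert-butyldimethylsilyl)oxy]-2-methylbutyl]pent-4-enoate | CC[C@H](C)[C@@H](O[Si](C)(C)C(C)(C)C)[C@@H](CC=C)C(=O)OC(C)(C)C | intermediate
9 | (R)-3,7-dimethylocta-1,6-diene ((R)-β-citronellene) | C=C[C@H](C)CCC=C(C)C | starting material
10 | 3,3-dimethyl-5-[(3R)-3-methylpent-4-en-1-yl]-1,2,4-trioxolane (ozonide, epimers at C5) | CC1(C)OOC(CC[C@@H](C)C=C)O1 | intermediate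
11 | (R)-4-methylhex-5-enal | C=C[C@H](C)CCC=O | intermediate
12 | (R)-4-methylhex-5-enoic acid | C=C[C@H](C)CCC(=O)O | intermediate
13 | (4R,5E,8R,9R,10S)-8-(tert-butoxycarbonyl)-9-[(tert-butyldimethylsilyl)oxy]-4,10-dimethyldodec-5-enoic acid | CC[C@H](C)[C@@H](O[Si](C)(C)C(C)(C)C)[C@@H](C/C=C/[C@H](C)CCC(=O)O)C(=O)OC(C)(C)C | intermediate
14 | (4S,8R,9R,10S)-8-(tert-butoxycarbonyl)-9-[(tert-butyldimethylsilyl)oxy]-4,10-dimethyldodecanoic acid | CC[C@H](C)[C@@H](O[Si](C)(C)C(C)(C)C)[C@@H](CCC[C@H](C)CCC(=O)O)C(=O)OC(C)(C)C | intermediate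
15 | tert-butyl (2R,6S)-2-[(1R,2S)-1-[(tert-butyldimethylsilyl)oxy]-2-methylbutyl]-9-(2,2-dimethyl-4,6-dioxo-1,3-dioxan-5-ylidene)-9-hydroxy-6-methylnonanoate | CC[C@H](C)[C@@H](O[Si](C)(C)C(C)(C)C)[C@@H](CCC[C@H](C)CCC(O)=C1C(=O)OC(C)(C)OC1=O)C(=O)OC(C)(C)C | intermediate
16 | methyl (R)-3-hydroxybutanoate | C[C@@H](O)CC(=O)OC | starting material
17 | tert-butyl (2R,6S)-2-[(1R,2S)-1-[(tert-butyldimethylsilyl)oxy]-2-methylbutyl]-6-methyl-9,11-dioxoundec-10-enoate (acylketene) | CC[C@H](C)[C@@H](O[Si](C)(C)C(C)(C)C)[C@@H](CCC[C@H](C)CCC(=O)C=C=O)C(=O)OC(C)(C)C | intermediate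
18 | 1-tert-butyl 11-[(2R)-4-methoxy-4-oxobutan-2-yl] (2R,6S)-2-[(1R,2S)-1-[(tert-butyldimethylsilyl)oxy]-2-methylbutyl]-6-methyl-9-oxoundecanedioate | CC[C@H](C)[C@@H](O[Si](C)(C)C(C)(C)C)[C@@H](CCC[C@H](C)CCC(=O)CC(=O)O[C@H](C)CC(=O)OC)C(=O)OC(C)(C)C | intermediate
19 | tert-butyl (2R,6S)-2-[(1R,2S)-1-[(tert-butyldimethylsilyl)oxy]-2-methylbutyl]-9-[(6R)-4-hydroxy-6-methyl-2-oxo-5,6-dihydro-2H-pyran-3-yl]-6-methyl-9-oxononanoate | CC[C@H](C)[C@@H](O[Si](C)(C)C(C)(C)C)[C@@H](CCC[C@H](C)CCC(=O)C1=C(O)C[C@@H](C)OC1=O)C(=O)OC(C)(C)C | intermediate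
20 | (2R,6S)-2-[(1R,2S)-1-hydroxy-2-methylbutyl]-9-[(6R)-4-hydroxy-6-methyl-2-oxo-5,6-dihydro-2H-pyran-3-yl]-6-methyl-9-oxononanoic acid | CC[C@H](C)[C@@H](O)[C@@H](CCC[C@H](C)CCC(=O)C1=C(O)C[C@@H](C)OC1=O)C(=O)O | target

**Summary**

Total step count: 12. Longest linear sequence: 10 steps (steps 1–5 and 8–12, from (S)-2-methylbutanoic acid).

**Steps most likely to fail**

Step 11. The stabilized C3 enolate may add too slowly to the methyl ester, so that retro-Claisen cleavage of the acylacetate or base-induced loss of the acyloxy group from C6 takes over. The fallback sets out from 16 and 14 and comes back at 19; it makes the ring first and attaches the chain afterwards. Compound 16 would be acetylated (Ac2O, pyridine, DMAP) to methyl (R)-3-acetoxybutanoate F1. Its far more nucleophilic acetate enolate (LiN(SiMe3)2, THF, −78 °C) should close the same C3–C4 bond to (R)-4-hydroxy-6-methyl-5,6-dihydro-2H-pyran-2-one F2. F2 would then be O-acylated with acid 14 (DCC, DMAP, CH2Cl2) to (2R)-2-methyl-6-oxo-3,6-dihydro-2H-pyran-4-yl (4S,8R,9R,10S)-8-(tert-butoxycarbonyl)-9-[(tert-butyldimethylsilyl)oxy]-4,10-dimethyldodecanoate F3, which the DMAP present should isomerize by 1,3 O-to-C acyl shift to 19.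

Step 8. Turnover at the allylically branched alkene of 12 may be slow, so that self-metathesis of 8 and ruthenium hydride double-bond migration erode the cross product. The fallback sets out from 5 (through its dianion 6) and from purchased (S)-3,7-dimethylocta-1,6-diene F4, the enantiomer of 9, and comes back at 14. It forms the C2–C3 bond by alkylation with the whole branched chain and leaves only an easy metathesis with an acrylate.
- Ozonolysis of F4 as in step 6, through 3,3-dimethyl-5-[(3S)-3-methylpent-4-en-1-yl]-1,2,4-trioxolane F5, but with NaBH4 work-up, would give (S)-4-methylhex-5-en-1-ol F6.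
- I2, PPh3 and imidazole would convert F6 into (S)-6-iodo-3-methylhex-1-ene F7.
- Alkylation of 6 with F7 (THF/DMPU, −78 → −10 °C) should give tert-butyl (2R,6S)-2-[(1R,2S)-1-hydroxy-2-methylbutyl]-6-methyloct-7-enoate F8 with the same anti selectivity as in step 4.
- Silylation as in step 5 would give tert-butyl (2R,6S)-2-[(1R,2S)-1-[(tert-butyldimethylsilyl)oxy]-2-methylbutyl]-6-methyloct-7-enoate F9.
- Cross-metathesis of F9 with acrylic acid, which does not self-couple, should give (2E,4S,8R,9R,10S)-8-(tert-butoxycarbonyl)-9-[(tert-butyldimethylsilyl)oxy]-4,10-dimethyldodec-2-enoic acid F10.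
- Hydrogenation of F10 under the conditions of step 9 returns to 14.

Step 6. Over-oxidation is possible, because the vinyl group also consumes ozone once the trisubstituted alkene is used up. The fallback sets out from 9 and comes back at 11. mCPBA (1.0 equiv, CH2Cl2, 0 °C), which is far more selective for the electron-rich alkene, would give 2,2-dimethyl-3-[(3R)-3-methylpent-4-en-1-yl]oxirane F11. Periodic acid (H5IO6, THF/H2O, 0 °C) would then open and cleave the epoxide to 11 and acetone.

**Further compounds**

F1 | step 11 | methyl (R)-3-acetoxybutanoate | CC(=O)O[C@H](C)CC(=O)OC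
F2 | step 11 | (R)-4-hydroxy-6-methyl-5,6-dihydro-2H-pyran-2-one | C[C@@H]1CC(O)=CC(=O)O1
F3 | step 11 | (2R)-2-methyl-6-oxo-3,6-dihydro-2H-pyran-4-yl (4S,8R,9R,10S)-8-(tert-butoxycarbonyl)-9-[(tert-butyldimethylsilyl)oxy]-4,10-dimethyldodecanoate | CC[C@H](C)[C@@H](O[Si](C)(C)C(C)(C)C)[C@@H](CCC[C@H](C)CCC(=O)OC1=CC(=O)O[C@H](C)C1)C(=O)OC(C)(C)C
F4 | step 8 | (S)-3,7-dimethylocta-1,6-diene | C=C[C@@H](C)CCC=C(C)C
F5 | step 8 | 3,3-dimethyl-5-[(3S)-3-methylpent-4-en-1-yl]-1,2,4-trioxolane | CC1(C)OOC(CC[C@H](C)C=C)O1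
F6 | step 8 | (S)-4-methylhex-5-en-1-ol | C=C[C@@H](C)CCCO
F7 | step 8 | (S)-6-iodo-3-methylhex-1-ene | C=C[C@@H](C)CCCI
F8 | step 8 | tert-butyl (2R,6S)-2-[(1R,2S)-1-hydroxy-2-methylbutyl]-6-methyloct-7-enoate | CC[C@H](C)[C@@H](O)[C@@H](CCC[C@H](C)C=C)C(=O)OC(C)(C)C
F9 | step 8 | tert-butyl (2R,6S)-2-[(1R,2S)-1-[(tert-butyldimethylsilyl)oxy]-2-methylbutyl]-6-methyloct-7-enoate | CC[C@H](C)[C@@H](O[Si](C)(C)C(C)(C)C)[C@@H](CCC[C@H](C)C=C)C(=O)OC(C)(C)C
F10 | step 8 | (2E,4S,8R,9R,10S)-8-(tert-butoxycarbonyl)-9-[(tert-butyldimethylsilyl)oxy]-4,10-dimethyldodec-2-enoic acid | CC[C@H](C)[C@@H](O[Si](C)(C)C(C)(C)C)[C@@H](CCC[C@H](C)/C=C/C(=O)O)C(=O)OC(C)(C)C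
F11 | step 6 | 2,2-dimethyl-3-[(3R)-3-methylpent-4-en-1-yl]oxirane | CC1(C)OC1CC[C@@H](C)C=C
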